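(All runs are simulated for an exercise; the scatter is artificial.)

Follow the share of target in all that became target or isomer of the product, the selectivity, and reckon with the fraction of it kept, not with what is made.

| setting | amber | Friday's | Saturday's |
|---|---|---|---|
| solid substrate | 22 mM | 20 mM | 5.0 mM |
| remark | run made earlier |  |  |
| time |  | 80 min | 250 min |

amber run (percent of the solid substrate charged)

| time / min | target / % | isomer of the product / % |
|---|---|---|
| 2.50 | 13 | 2 |
| 5.00 | 36 | 4 |
| 12.0 | 66 | 11 |
| 30.0 | 80 | 18 |

(standard deviation of a reading: 2 percentage points)

- solid, in amounts per volume of the solution: solid substrate
- at the start none of the solid substrate is in solution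
- in a conversion other conformer counts as not yet reacted
- what has only dissolved of solid substrate counts as not reacted

- which of the two ends with the higher share of target in all that became target or isomer of the product ("neither" if they lie within 2 percentage points) (Friday's / Saturday's / neither)
- share of target in all that became target or isomer of the product, Friday's
- share of target in all that became target or isomer of the product, Saturday's

I take every step as first-order, so that the charge drops out and both flasks follow the amber curve. From above: the last amber reading puts the share at 81.6%, and I expect it no higher later, so that is my ceiling for both flasks. From below: at 12.0 min the share read 85.7%. If the whole fall up to 30.0 min were target turning into isomer of the product, the fraction kept would shrink at 0.00271 min⁻¹, which I call the leak ceiling. It is a ceiling on the loss, as 23.0% was still unreacted at 12.0 min, so fresh isomer of the product sits in that fall too. Carried on from 30.0 min, it leaves 71.3% in Friday's flask and 45.0% in Saturday's. Saturday's flask stands longer on that slope, so I name Friday's as higher.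

The forecast says neither, with 81.5% for Friday's and 81% for Saturday's, since with all steps first-order “the final split doesn't depend on charge”; both values lie inside my bracket, its Friday's value about level with my ceiling and its Saturday's value above my floor.

The flask gives Friday's: 78.9% for Friday's and 74.3% for Saturday's, both inside the bracket.

    starting material ⇌ other conformer (K = 1.60, k = 0.0360 min⁻¹)
    solid substrate ⇌ starting material, rate k2*(cs2 - [starting material]) while solid is left; crystals form when [starting material] > cs2 (solubility = 19.0 mM, k = 0.480 min⁻¹)
    starting material → target (k = 0.140 min⁻¹)
    target ⇌ isomer of the product (K = 0.740, k = 6.00 × 10⁻⁴ min⁻¹)
    other conformer → isomer of the product (k = 0.190 min⁻¹)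

Friday's charge held to Saturday's time gives 74.4%, so over that stretch the fraction kept shrinks on average at 3.51 × 10⁻⁴ min⁻¹, slower than the leak ceiling. The neighbour is Friday's flask left until 5.0 h. From 78.9%, the leak ceiling leaves a floor of 43.5%, and the slower slope gives 73.1%. That flask holds 73.2% target and 26.8% isomer of the product, a share of 73.2%.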